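**Retrosynthetic overview**

1. Ring labels: upper flavan unit A (benzo ring), C (pyran), B (aryl on C2); lower unit D (benzo ring), F (pyran), E (aryl); G is the bridging galloyl ring. The last step is hydrogenolysis of all phenol protecting groups from the protected macrocycle.
2. Key disconnection: both aryl bonds of C4 of the upper flavan, C4–C4a (ring A) and C4–C8 (ring D), are cut back to one open-chain aldehyde whose CHO carbon is C4. Forward, ring C closes first through C4–C4a and the 16-membered ring second through C4–C8, in one flask.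
3. Enabling feature: C4 is a diarylmethine carbon between two phloroglucinol-type carbons, C4a of ring A (ortho/para to O1, O5, O7) and C8 of ring D (ortho/para to its O1, O7, O5). One aldehyde carbon can therefore be arylated twice, and the galloyloxy group on C3 steers the second arylation trans.
4. The aldehyde comes from esterification of a ring-G carboxylic acid with penta-O-benzyl-epigallocatechin (rings D, F, E from the chiral pool). C2 and C3 of the upper unit come from a Sharpless epoxide opened by the ring-A phenoxide (inversion at C2) and a Mitsunobu galloylation (inversion at C3).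
5. The ring B–O–ring G diaryl ether is made at the outset by Ullmann coupling. Order of ring formation: ketal dioxole (protecting ring), epoxide (temporary), ring C, macrocycle.

Key step: step 16

Remark on the chemistry: all phenols are carried as benzyl ethers (Bn), except the catechol of ring G, which is a diphenylmethylene ketal; TBS = tert-butyldimethylsilyl. ArB = 3,4,5-tris(benzyloxy)-2-{[6-(allyloxycarbonyl)-2,2-diphenyl-1,3-benzodioxol-4-yl]oxy}phenyl. Gallic acid, 3,4,5-tris(benzyloxy)benzaldehyde, (triphenylphosphoranylidene)acetaldehyde, 3,5-bis(benzyloxy)phenol, 3,4,5-tris(benzyloxy)benzoic acid and (−)-epigallocatechin are taken as purchasable.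

**Route**

Step 1
Reactants: 1 gallic acid
Product: 2 allyl gallate (allyl 3,4,5-trihydroxybenzoate)
Conditions: allyl alcohol (solvent), cat. H2SO4, 90 °C
Reagents that add atoms: allyl alcohol, C=CCO
Why: Fischer esterification touches only the carboxyl group, and the allyl ester can later be removed by palladium-catalysed allyl transfer in the presence of the other esters of the route.

Step 2
Reactants: 2 allyl gallate
Product: 3 allyl 7-hydroxy-2,2-diphenyl-1,3-benzodioxole-5-carboxylate
Conditions: Ph2CCl2 (1.1 equiv), neat, 170 °C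
Reagents that add atoms: dichlorodiphenylmethane, ClC(Cl)(c1ccccc1)c1ccccc1
Why: Catechol ketalisation with a gem-dichloride can only bridge two adjacent hydroxyls (the two possible pairs are equivalent by symmetry), so one meta hydroxyl, the future diaryl ether oxygen, stays free.

Step 3
Reactants: 4 3,4,5-tris(benzyloxy)benzaldehyde
Product: 5 2-bromo-3,4,5-tris(benzyloxy)benzaldehyde
Conditions: NBS, MeCN, 0 °C → rt
Reagents that add atoms: N-bromosuccinimide, O=C1CCC(=O)N1Br
Why: Electrophilic aromatic bromination should occur at one of the two equivalent free ring positions, which are ortho and para to benzyloxy groups, and the formyl group deactivates the ring against a second bromination.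

Step 4
Reactants: 5 2-bromo-3,4,5-tris(benzyloxy)benzaldehyde; 3 allyl 7-hydroxy-2,2-diphenyl-1,3-benzodioxole-5-carboxylate
Product: 6 allyl 7-[4,5,6-tris(benzyloxy)-2-formylphenoxy]-2,2-diphenyl-1,3-benzodioxole-5-carboxylate (ArB–CHO)
Conditions: CuI (10 mol %), picolinic acid (20 mol %), K3PO4, DMSO, 90 °C
Reagents that add atoms: none
Why: Ullmann diaryl ether synthesis; the ortho formyl group activates the C–Br bond, and the ketal-tied phenol is a small nucleophile, so the hindered ring B–O–ring G ether should form.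

Step 5
Reactants: 6 ArB–CHO; 7 (triphenylphosphoranylidene)acetaldehyde
Product: 8 (E)-3-ArB-prop-2-enal
Conditions: toluene, 90 °C
Reagents that add atoms: none
Why: A Wittig reaction with the stabilised formyl ylide adds the two carbons that become C3 and C4 and should give the E enal, without touching the allyl ester that a reduction-based route to the allylic alcohol would destroy.

Step 6
Reactants: 8 (E)-3-ArB-prop-2-enal
Product: 9 (E)-3-ArB-prop-2-en-1-ol
Conditions: NaBH4, CeCl3·7H2O, MeOH/THF, 0 °C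
Reagents that add atoms: none
Why: Luche reduction delivers hydride to the carbonyl carbon only, so the alkene and the benzoate-type allyl ester should survive.

Step 7
Reactants: 9 (E)-3-ArB-prop-2-en-1-ol
Product: 10 [(2S,3S)-3-ArB-oxiran-2-yl]methanol
Conditions: Ti(OiPr)4 (10 mol %), L-(+)-diisopropyl tartrate (14 mol %), t-BuOOH, 4 Å MS, CH2Cl2, −20 °C; non-acidic work-up
Reagents that add atoms: tert-butyl hydroperoxide, CC(C)(C)OO
Why: Sharpless asymmetric epoxidation of the E allylic alcohol; the L-(+)-tartrate complex sets both epoxide carbons as (2S,3S), and only the allylic-alcohol alkene reacts, so the allyl ester alkene is left alone.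

Step 8
Reactants: 10 [(2S,3S)-3-ArB-oxiran-2-yl]methanol
Product: 11 tert-butyl{[(2S,3S)-3-ArB-oxiran-2-yl]methoxy}dimethylsilane
Conditions: TBSCl, imidazole, CH2Cl2, 0 °C → rt
Reagents that add atoms: tert-butyldimethylsilyl chloride, CC(C)(C)[Si](C)(C)Cl
Why: Silylation of the primary alcohol removes the possibility of epoxide migration under base and marks the carbon that will become the aldehyde.

Step 9
Reactants: 11 silyl epoxide; 12 3,5-bis(benzyloxy)phenol
Product: 13 (2S,3R)-3-ArB-3-[3,5-bis(benzyloxy)phenoxy]-1-(tert-butyldimethylsilyloxy)propan-2-ol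
Conditions: 12 (2.5 equiv), Cs2CO3 (0.3 equiv), DMF, 70 °C
Reagents that add atoms: none
Why: Base-mediated SN2 opening of a 3-aryl-2,3-epoxy alcohol derivative by a phenoxide at the benzylic carbon (the other carbon is deactivated by the adjacent CH2O group) forms the O1–C2 aryl ether with inversion, which sets flavan C2 as R; excess phenol buffers the new alkoxide against silyl migration.

Step 10
Reactants: 13 hydroxy ether; 14 3,4,5-tris(benzyloxy)benzoic acid
Product: 15 (2R,3R)-3-ArB-3-[3,5-bis(benzyloxy)phenoxy]-1-(tert-butyldimethylsilyloxy)propan-2-yl 3,4,5-tris(benzyloxy)benzoate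
Conditions: PPh3, DIAD, toluene, 0 °C → rt
Reagents that add atoms: none
Why: Mitsunobu esterification installs the galloyl group with inversion at the carbinol carbon, which converts the 2,3-trans-type (erythro) relation left by the epoxide opening into the 2,3-cis-type (threo) relation of the epi series and sets flavan C3 as R.

Step 11
Reactants: 15 allyl ester
Product: 16 carboxylic acid (15 with CO2H in place of the allyl ester on ring G)
Conditions: Pd(PPh3)4 (5 mol %), morpholine, THF, rt
Reagents that add atoms: none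
Why: Palladium-catalysed allyl transfer to morpholine through a π-allyl complex cleaves only the allyl ester, so the secondary galloyl ester, the silyl ether, the ketal and the benzyl ethers should remain.

Step 12
Reactants: 17 (−)-epigallocatechin
Product: 18 5,7,3',4',5'-penta-O-benzyl-(−)-epigallocatechin
Conditions: BnBr (5.5 equiv), K2CO3, DMF, −20 °C → rt, argon
Reagents that add atoms: benzyl bromide, BrCc1ccccc1
Why: Williamson etherification with a carbonate base alkylates the five phenols and leaves the much less acidic secondary 3-OH free; low temperature and exclusion of air limit oxidation and C2 epimerisation of the pyrogallol unit.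

Step 13
Reactants: 16 carboxylic acid; 18 penta-O-benzyl-epigallocatechin
Product: 19 seco ester (16 esterified through its ring-G carboxyl with the 3-OH of 18)
Conditions: DCC, DMAP (cat.), CH2Cl2, rt
Reagents that add atoms: none
Why: Steglich esterification is the standard way to galloylate the 3-OH of benzylated flavan-3-ols, and here the acid has no ortho substituent and the only free hydroxyl is that of 18.

Step 14
Reactants: 19 seco ester
Product: 20 primary alcohol (19 with CH2OH in place of CH2OTBS)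
Conditions: HF·pyridine, THF/pyridine, 0 °C
Reagents that add atoms: none
Why: Buffered fluoride cleaves the primary silyl ether under mildly acidic conditions, which should suppress migration of the neighbouring galloyl group to the freed hydroxyl.

Step 15
Reactants: 20 primary alcohol
Product: 21 open-chain aldehyde, (2S,3R)-3-aryl-3-[3,5-bis(benzyloxy)phenoxy]-2-[3,4,5-tris(benzyloxy)benzoyloxy]propanal (aryl = ring B carrying ring G and the lower unit)
Conditions: Dess–Martin periodinane, CH2Cl2, 0 °C → rt; used crude at once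
Reagents that add atoms: none
Why: Dess–Martin oxidation is near neutral, so the α-acyloxy stereocentre and the β-aryloxy group should survive long enough for immediate use.

Step 16
Reactants: 21 open-chain aldehyde
Product: 24 protected macrocycle (the target as its tridecabenzyl ether with a diphenylmethylene ketal on ring G), via 4-hydroxyflavan 22 (not isolated), via flavan-4-yl cation 23 (not isolated)
Conditions: TMSOTf (0.5 equiv), 4 Å MS, CH2Cl2, slow addition of 21 to about 1 mM, −78 → −20 °C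
Reagents that add atoms: none
Why: TMSOTf turns the aldehyde carbon (C4) into a silyloxycarbenium ion that is attacked by an ortho carbon of the 3,5-bis(benzyloxy)phenyl ether (future C4a) in a 6-exo-trig Friedel–Crafts hydroxyalkylation that closes ring C and gives 22; the acid then ionises the C4–O bond to cation 23, and C8 of ring D of the tethered epigallocatechin captures it, closing the 16-membered ring by an intramolecular Friedel–Crafts alkylation in which the cationic carbon lies in the new ring. The closest known reaction types are the acid-mediated cyclisation of 3-aryloxypropanals to chroman-4-ols, the Lewis-acid coupling of 4-oxygenated benzylated flavan-3-ol electrophiles with flavan-3-ol nucleophiles (also in tethered form) and, for the sum, the twofold arylation of an aldehyde to a diarylmethane. C4 is the only new stereocentre: the configuration of 22 is erased on ionisation, and the arene should add to 23 anti to the C3 galloyloxy group (acyloxonium participation, axial attack on the half-chair with ring B equatorial), giving the 3,4-trans 4R (4β) arrangement usual for 2,3-cis flavan-4-yl cations. Ring A is preferred over C6' of ring B (which would give an indane) because the phloroglucinol-type carbon is far more nucleophilic and closes a six- rather than a five-membered ring, and its two ortho carbons are equivalent. C8 is preferred over C6 of ring D by the known C8 preference of 5,7-di-O-benzyl flavan-3-ols, and ring closure is favoured over oligomerisation by slow addition at high dilution. C2 and C3 are not affected, because no bond to either is broken.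

Step 17
Reactants: 24 protected macrocycle
Product: 25 CNP0601265.1
Conditions: H2 (1 atm), Pd(OH)2/C, THF/MeOH/H2O, rt
Reagents that add atoms: none
Why: Hydrogenolysis removes the 13 benzyl ethers and the diphenylmethylene ketal in one operation, while the esters, the diaryl ether and the benzylic O1–C2 bonds of the flavan rings are expected to survive as in other procyanidin gallate deprotections.

**Compound list**

1 | gallic acid | OC(=O)c1cc(O)c(O)c(O)c1 | starting material
2 | allyl gallate | C=CCOC(=O)c1cc(O)c(O)c(O)c1 | intermediate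
3 | allyl 7-hydroxy-2,2-diphenyl-1,3-benzodioxole-5-carboxylate | C=CCOC(=O)c1cc(O)c2OC(c9ccccc9)(c9ccccc9)Oc2c1 | intermediate
4 | 3,4,5-tris(benzyloxy)benzaldehyde | O=Cc1cc(OCc9ccccc9)c(OCc9ccccc9)c(OCc9ccccc9)c1 | starting material
5 | 2-bromo-3,4,5-tris(benzyloxy)benzaldehyde | O=Cc1cc(OCc9ccccc9)c(OCc9ccccc9)c(OCc9ccccc9)c1Br | intermediate
6 | allyl 7-[4,5,6-tris(benzyloxy)-2-formylphenoxy]-2,2-diphenyl-1,3-benzodioxole-5-carboxylate (ArB–CHO) | O=Cc1cc(OCc9ccccc9)c(OCc9ccccc9)c(OCc9ccccc9)c1Oc1cc(cc8OC(c9ccccc9)(c9ccccc9)Oc18)C(=O)OCC=C | intermediate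
7 | (triphenylphosphoranylidene)acetaldehyde | O=CC=P(c1ccccc1)(c1ccccc1)c1ccccc1 | starting material
8 | (E)-3-ArB-prop-2-enal | O=C/C=C/c1cc(OCc9ccccc9)c(OCc9ccccc9)c(OCc9ccccc9)c1Oc1cc(cc8OC(c9ccccc9)(c9ccccc9)Oc18)C(=O)OCC=C | intermediate
9 | (E)-3-ArB-prop-2-en-1-ol | OC/C=C/c1cc(OCc9ccccc9)c(OCc9ccccc9)c(OCc9ccccc9)c1Oc1cc(cc8OC(c9ccccc9)(c9ccccc9)Oc18)C(=O)OCC=C | intermediate
10 | [(2S,3S)-3-ArB-oxiran-2-yl]methanol | OC[C@@H]1O[C@H]1c1cc(OCc9ccccc9)c(OCc9ccccc9)c(OCc9ccccc9)c1Oc1cc(cc8OC(c9ccccc9)(c9ccccc9)Oc18)C(=O)OCC=C | intermediate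
11 | tert-butyl{[(2S,3S)-3-ArB-oxiran-2-yl]methoxy}dimethylsilane | CC(C)(C)[Si](C)(C)OC[C@@H]1O[C@H]1c1cc(OCc9ccccc9)c(OCc9ccccc9)c(OCc9ccccc9)c1Oc1cc(cc8OC(c9ccccc9)(c9ccccc9)Oc18)C(=O)OCC=C | intermediate
12 | 3,5-bis(benzyloxy)phenol | Oc1cc(OCc9ccccc9)cc(OCc9ccccc9)c1 | starting material
13 | (2S,3R)-3-ArB-3-[3,5-bis(benzyloxy)phenoxy]-1-(tert-butyldimethylsilyloxy)propan-2-ol | CC(C)(C)[Si](C)(C)OC[C@H](O)[C@H](Oc1cc(OCc9ccccc9)cc(OCc9ccccc9)c1)c1cc(OCc9ccccc9)c(OCc9ccccc9)c(OCc9ccccc9)c1Oc1cc(cc8OC(c9ccccc9)(c9ccccc9)Oc18)C(=O)OCC=C | intermediate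
14 | 3,4,5-tris(benzyloxy)benzoic acid | OC(=O)c1cc(OCc9ccccc9)c(OCc9ccccc9)c(OCc9ccccc9)c1 | starting material
15 | (2R,3R)-3-ArB-3-[3,5-bis(benzyloxy)phenoxy]-1-(tert-butyldimethylsilyloxy)propan-2-yl 3,4,5-tris(benzyloxy)benzoate | CC(C)(C)[Si](C)(C)OC[C@@H](OC(=O)c1cc(OCc9ccccc9)c(OCc9ccccc9)c(OCc9ccccc9)c1)[C@H](Oc1cc(OCc9ccccc9)cc(OCc9ccccc9)c1)c1cc(OCc9ccccc9)c(OCc9ccccc9)c(OCc9ccccc9)c1Oc1cc(cc8OC(c9ccccc9)(c9ccccc9)Oc18)C(=O)OCC=C | intermediate
16 | carboxylic acid: 15 with CO2H in place of the allyl ester on ring G | CC(C)(C)[Si](C)(C)OC[C@@H](OC(=O)c1cc(OCc9ccccc9)c(OCc9ccccc9)c(OCc9ccccc9)c1)[C@H](Oc1cc(OCc9ccccc9)cc(OCc9ccccc9)c1)c1cc(OCc9ccccc9)c(OCc9ccccc9)c(OCc9ccccc9)c1Oc1cc(cc8OC(c9ccccc9)(c9ccccc9)Oc18)C(=O)O | intermediate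
17 | (−)-epigallocatechin, (2R,3R) | O[C@@H]1Cc2c(O)cc(O)cc2O[C@@H]1c1cc(O)c(O)c(O)c1 | starting material
18 | 5,7,3',4',5'-penta-O-benzyl-(−)-epigallocatechin | O[C@@H]1Cc2c(OCc9ccccc9)cc(OCc9ccccc9)cc2O[C@@H]1c1cc(OCc9ccccc9)c(OCc9ccccc9)c(OCc9ccccc9)c1 | intermediate
19 | seco ester: ring-G carboxyl of 16 esterified with the 3-OH of 18; (2R,3R) chain, (2R,3R) flavan | CC(C)(C)[Si](C)(C)OC[C@@H](OC(=O)c1cc(OCc9ccccc9)c(OCc9ccccc9)c(OCc9ccccc9)c1)[C@H](Oc1cc(OCc9ccccc9)cc(OCc9ccccc9)c1)c1cc(OCc9ccccc9)c(OCc9ccccc9)c(OCc9ccccc9)c1Oc1cc(cc8OC(c9ccccc9)(c9ccccc9)Oc18)C(=O)O[C@@H]1Cc2c(OCc9ccccc9)cc(OCc9ccccc9)cc2O[C@@H]1c1cc(OCc9ccccc9)c(OCc9ccccc9)c(OCc9ccccc9)c1 | intermediate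
20 | primary alcohol: 19 with the silyl group removed; (2R,3R) chain | OC[C@@H](OC(=O)c1cc(OCc9ccccc9)c(OCc9ccccc9)c(OCc9ccccc9)c1)[C@H](Oc1cc(OCc9ccccc9)cc(OCc9ccccc9)c1)c1cc(OCc9ccccc9)c(OCc9ccccc9)c(OCc9ccccc9)c1Oc1cc(cc8OC(c9ccccc9)(c9ccccc9)Oc18)C(=O)O[C@@H]1Cc2c(OCc9ccccc9)cc(OCc9ccccc9)cc2O[C@@H]1c1cc(OCc9ccccc9)c(OCc9ccccc9)c(OCc9ccccc9)c1 | intermediate
21 | open-chain aldehyde: (2S,3R)-2-galloyloxy-3-aryloxy-3-arylpropanal carrying ring G and the lower unit | O=C[C@@H](OC(=O)c1cc(OCc9ccccc9)c(OCc9ccccc9)c(OCc9ccccc9)c1)[C@H](Oc1cc(OCc9ccccc9)cc(OCc9ccccc9)c1)c1cc(OCc9ccccc9)c(OCc9ccccc9)c(OCc9ccccc9)c1Oc1cc(cc8OC(c9ccccc9)(c9ccccc9)Oc18)C(=O)O[C@@H]1Cc2c(OCc9ccccc9)cc(OCc9ccccc9)cc2O[C@@H]1c1cc(OCc9ccccc9)c(OCc9ccccc9)c(OCc9ccccc9)c1 | intermediate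
22 | 4-hydroxyflavan: ring C closed, (2R,3R), C4 hydroxyl of either configuration, lower unit still attached only through the ring-G ester | O=C(O[C@@H]1C(O)c2c(OCc9ccccc9)cc(OCc9ccccc9)cc2O[C@@H]1c1cc(OCc9ccccc9)c(OCc9ccccc9)c(OCc9ccccc9)c1Oc1cc(cc8OC(c9ccccc9)(c9ccccc9)Oc18)C(=O)O[C@@H]1Cc2c(OCc9ccccc9)cc(OCc9ccccc9)cc2O[C@@H]1c1cc(OCc9ccccc9)c(OCc9ccccc9)c(OCc9ccccc9)c1)c1cc(OCc9ccccc9)c(OCc9ccccc9)c(OCc9ccccc9)c1 | intermediate
23 | flavan-4-yl cation derived from 22 | O=C(O[C@@H]1[CH+]c2c(OCc9ccccc9)cc(OCc9ccccc9)cc2O[C@@H]1c1cc(OCc9ccccc9)c(OCc9ccccc9)c(OCc9ccccc9)c1Oc1cc(cc8OC(c9ccccc9)(c9ccccc9)Oc18)C(=O)O[C@@H]1Cc2c(OCc9ccccc9)cc(OCc9ccccc9)cc2O[C@@H]1c1cc(OCc9ccccc9)c(OCc9ccccc9)c(OCc9ccccc9)c1)c1cc(OCc9ccccc9)c(OCc9ccccc9)c(OCc9ccccc9)c1 | intermediate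
24 | protected macrocycle: the target with 13 O-benzyl groups and a diphenylmethylene ketal on the 4,5-oxygens of ring G; upper unit (2R,3R,4R), lower unit (2R,3R) | O=C(O[C@@H]1[C@@H]2c3c(OCc9ccccc9)cc(OCc9ccccc9)cc3O[C@@H]1c1cc(OCc9ccccc9)c(OCc9ccccc9)c(OCc9ccccc9)c1Oc1cc(cc8OC(c9ccccc9)(c9ccccc9)Oc18)C(=O)O[C@@H]1Cc3c(OCc9ccccc9)cc(OCc9ccccc9)c2c3O[C@@H]1c1cc(OCc9ccccc9)c(OCc9ccccc9)c(OCc9ccccc9)c1)c1cc(OCc9ccccc9)c(OCc9ccccc9)c(OCc9ccccc9)c1 | intermediate
25 | CNP0601265.1: epigallocatechin 3-O-gallate-(4β→8)-epigallocatechin whose lower 3-O-galloyl group is joined through its 3-oxygen to C2' of ring B of the upper unit | O=C(O[C@@H]1[C@@H]2c3c(O)cc(O)cc3O[C@@H]1c1cc(O)c(O)c(O)c1Oc1cc(cc(O)c1O)C(=O)O[C@@H]1Cc3c(O)cc(O)c2c3O[C@@H]1c1cc(O)c(O)c(O)c1)c1cc(O)c(O)c(O)c1 | target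

**Step count and risks**

Total step count: 17. Longest linear sequence: 15 steps (steps 1, 2, 4–11, 13–17, from gallic acid).

Steps most likely to fail:

Step 16. The ring-D arene may add through C6 instead of C8, the cation may be captured by a second molecule (oligomerisation), or the aryloxide may be lost from C2 by β-elimination before ring C closes. Fallback: the two C–C bonds are made without the macrocyclic constraint and the large ring is closed as a lactone. It sets out from 15. HF·pyridine removes the silyl group to give the primary alcohol F1, and Dess–Martin oxidation gives the aldehyde F2. TMSOTf in CH2Cl2 at −78 → −20 °C with an excess of 18 should close ring C and join C4 to C8 of the free flavan in the usual intermolecular sense, giving the dimeric allyl ester F3. Pd(PPh3)4/morpholine frees the seco acid F4. A Yamaguchi macrolactonisation (2,4,6-trichlorobenzoyl chloride, Et3N, then DMAP, toluene, high dilution) onto the 3-hydroxyl of the lower unit should come back to the route at 24.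

Step 9. The phenoxide may attack the non-benzylic epoxide carbon, the ambident phenoxide may alkylate on carbon instead of oxygen, or the silyl group may migrate to the newly formed alkoxide. Fallback: the opening is run on the unprotected epoxy alcohol, where attack at the benzylic carbon is the established course and no silyl group can migrate. It sets out from 10. Compound 12 with KOtBu (0.5 equiv) in t-BuOH at 70 °C should give the (2S,3R)-diol F5. TBSCl/imidazole at 0 °C then silylates the primary hydroxyl only, coming back to the route at 13.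

Step 10. Substitution at the hindered carbinol may be slow and give way to elimination, or inversion may be eroded by participation of the neighbouring electron-rich aryl ring. Fallback: the carbinol is inverted by oxidation and reduction instead of substitution. It sets out from 13. Dess–Martin oxidation gives the ketone F6. LiBH(s-Bu)3 in THF at −78 °C should reduce it in the Felkin–Anh sense (hydride anti to the aryloxy group) to the (2R,3R)-alcohol F7. DCC/DMAP esterification with 14, with retention, comes back to the route at 15.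

Further compounds
F1 | step 16 | primary alcohol: 15 with the silyl group removed, allyl ester kept | OC[C@@H](OC(=O)c1cc(OCc9ccccc9)c(OCc9ccccc9)c(OCc9ccccc9)c1)[C@H](Oc1cc(OCc9ccccc9)cc(OCc9ccccc9)c1)c1cc(OCc9ccccc9)c(OCc9ccccc9)c(OCc9ccccc9)c1Oc1cc(cc8OC(c9ccccc9)(c9ccccc9)Oc18)C(=O)OCC=C
F2 | step 16 | aldehyde from F1, (2S,3R), allyl ester kept | O=C[C@@H](OC(=O)c1cc(OCc9ccccc9)c(OCc9ccccc9)c(OCc9ccccc9)c1)[C@H](Oc1cc(OCc9ccccc9)cc(OCc9ccccc9)c1)c1cc(OCc9ccccc9)c(OCc9ccccc9)c(OCc9ccccc9)c1Oc1cc(cc8OC(c9ccccc9)(c9ccccc9)Oc18)C(=O)OCC=C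
F3 | step 16 | 4β→8 dimer: (2R,3R,4R) upper flavan 3-O-gallate joined at C4 to C8 of 18, ring-G allyl ester, lower 3-OH free | O=C(c1cc(OCc9ccccc9)c(OCc9ccccc9)c(OCc9ccccc9)c1)O[C@@H]1[C@@H](c2c(OCc9ccccc9)cc(OCc9ccccc9)c3C[C@@H](O)[C@@H](c4cc(OCc9ccccc9)c(OCc9ccccc9)c(OCc9ccccc9)c4)Oc23)c2c(OCc9ccccc9)cc(OCc9ccccc9)cc2O[C@@H]1c1cc(OCc9ccccc9)c(OCc9ccccc9)c(OCc9ccccc9)c1Oc1cc(cc8OC(c9ccccc9)(c9ccccc9)Oc18)C(=O)OCC=C
F4 | step 16 | seco acid: F3 with CO2H in place of the allyl ester | O=C(c1cc(OCc9ccccc9)c(OCc9ccccc9)c(OCc9ccccc9)c1)O[C@@H]1[C@@H](c2c(OCc9ccccc9)cc(OCc9ccccc9)c3C[C@@H](O)[C@@H](c4cc(OCc9ccccc9)c(OCc9ccccc9)c(OCc9ccccc9)c4)Oc23)c2c(OCc9ccccc9)cc(OCc9ccccc9)cc2O[C@@H]1c1cc(OCc9ccccc9)c(OCc9ccccc9)c(OCc9ccccc9)c1Oc1cc(cc8OC(c9ccccc9)(c9ccccc9)Oc18)C(=O)O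
F5 | step 9 | (2S,3R)-3-ArB-3-[3,5-bis(benzyloxy)phenoxy]propane-1,2-diol | OC[C@H](O)[C@H](Oc1cc(OCc9ccccc9)cc(OCc9ccccc9)c1)c1cc(OCc9ccccc9)c(OCc9ccccc9)c(OCc9ccccc9)c1Oc1cc(cc8OC(c9ccccc9)(c9ccccc9)Oc18)C(=O)OCC=C
F6 | step 10 | (R)-1-ArB-1-[3,5-bis(benzyloxy)phenoxy]-3-(tert-butyldimethylsilyloxy)propan-2-one | CC(C)(C)[Si](C)(C)OCC(=O)[C@H](Oc1cc(OCc9ccccc9)cc(OCc9ccccc9)c1)c1cc(OCc9ccccc9)c(OCc9ccccc9)c(OCc9ccccc9)c1Oc1cc(cc8OC(c9ccccc9)(c9ccccc9)Oc18)C(=O)OCC=C
F7 | step 10 | (2R,3R)-3-ArB-3-[3,5-bis(benzyloxy)phenoxy]-1-(tert-butyldimethylsilyloxy)propan-2-ol | CC(C)(C)[Si](C)(C)OC[C@@H](O)[C@H](Oc1cc(OCc9ccccc9)cc(OCc9ccccc9)c1)c1cc(OCc9ccccc9)c(OCc9ccccc9)c(OCc9ccccc9)c1Oc1cc(cc8OC(c9ccccc9)(c9ccccc9)Oc18)C(=O)OCC=C
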